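1.55 mM min⁻¹ was what I read from Saturday's run as the plateau rate, the concentration of target gained per minute once the climb runs straight, and I meant to carry it to the new flask as an apparent zero order in the solid substrate.

| flask | solid substrate | gas | remark | time |
|---|---|---|---|---|
| Saturday's | 0.025 M | 2.7 mM (held) | run made earlier |  |
| flask | 0.050 M | 2.7 mM (held) |  | 12 min |

- Saturday's (time / min: target / %, solid product / %): 0.500: 0.9, 0.5; 1.00: 3.1, 0; 1.33: 5.0, 0; 2.00: 9.8, 0; 2.50: 12.4, 0

(standard deviation of a reading: 0.5 percentage points)

- amounts and yields of target count solid product too
- given per volume of solution although it is solid: solid substrate, solid product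
- at the start none of the solid substrate is in solution
- at the start none of the gas is in solution
- dissolved substrate means what is dissolved; the solid is not counted in it

* amount of target and solid product together at 12 min, in percent of the solid substrate charged
* concentration of dissolved substrate in solution at 12 min, in percent of saturation

I read Saturday's table downward. The solid product column showed 0.5% in the first row, which equals the scatter of 0.5 percentage points, and 0% in the next, so I read no solid product there. The target column climbed from 3.1% in the second row to 12.4% in the last, and on Saturday's charge that climb is the plateau rate. Followed back from the second row, the line reached zero at 0.500 min, a rough lag, since the first row's 0.9% lies above that line. I then assumed that the rate held to 12 min at twice Saturday's charge. That gave 17.8 mM, less than the 0.050 M charged, so solid stayed in my reckoning, and y came to 35.6%. For [dissolved substrate] I had no reckoning.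

The forecast put y at 38% (30% to 55%), above my figure, and saturation at 80% (50% to 98%), saying “the saturation level is a guess”.

The flask gave 38.6% for y, and 35.4% of saturation, below the forecast's low end.

    solid substrate ⇌ dissolved substrate, rate k1*(cs1 - [dissolved substrate]) while solid is left; crystals form when [dissolved substrate] > cs1 (solubility = 5.30 mM, k = 0.00973 s⁻¹)
    dissolved substrate + partner → target (k = 6.22 L mol⁻¹ s⁻¹)
    2 dissolved substrate → side product (k = 0.729 L mol⁻¹ s⁻¹)
    solid product ⇌ target, rate k4*(cs4 - [target]) while solid is left; crystals form when [target] > cs4 (solubility = 17.0 mM, k = 0.217 s⁻¹)
    2 partner → homo dimer (k = 2.67 L mol⁻¹ s⁻¹)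
    partner → decomposed reagent (k = 0.00502 s⁻¹)
    gas ⇌ partner, rate k7*(csat - [partner]) (kL = 0.245 s⁻¹)

Put back through the rule, this flask's 38.6% of 0.050 M is 19.3 mM, or 1.68 mM min⁻¹ over the 11.5 min after the lag, against the 1.55 mM min⁻¹ read on Saturday. The same reckoning on the neighbour charged with 0.12 M of solid substrate divided 17.8 mM by that charge and gave 14.8%. That neighbour gave 16.1%, which is 19.3 mM, with 79.5% of its charge still solid.

The readings were computed for an exercise; the scatter is artificial.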